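**Plan**
- Retrosynthesis: the two phenols are traced back to aryl benzyl ethers. The C2–C3 bond of the tridecane chain (acetoxy-bearing carbon to the first CH2 of the undecyl chain) is then cut to a racemic 1-bromoalkyl acetate and undecylzinc bromide. The C2–Br and C2–OAc bonds go back to an arylacetaldehyde plus acetyl bromide, and the C1–C2 bond to 3,5-bis(benzyloxy)benzaldehyde by one-carbon homologation.
- Forward: no ring is formed, since the 1,3,5-trisubstituted benzene ring is bought. The chain is joined in the order ArCHO → ArCH2CHO → ArCH2CH(Br)OAc → ArCH2CH(OAc)C11H23, followed by debenzylation.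
- Enabling feature: C2 carries the target's own acetate, O–C(=O)CH3, between the benzylic C1 methylene and the C3 methylene. With a geminal bromine this carbon becomes a precursor of an α-acetoxyalkyl radical, and the ester carbonyl oxygen can bind nickel. The acetate is therefore the activating group and stays in the product; only the two ring oxygens need temporary benzyl groups.
- Stereochemistry: the single stereocentre (C2, R) is set in the nickel-catalysed coupling by the chiral ligand. The step is stereoconvergent, so both enantiomers of the racemic bromo ester are funnelled into the R acetate.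

Key step: step 5

Assumption: which antipode of the bis(oxazoline) ligand gives the R ester cannot be read from the structure; the antipode that gives R is used, identified by one pair of test couplings with the two ligand antipodes.

**Route**

Step 1
Reactants: 1 3,5-bis(benzyloxy)benzaldehyde
Product: 2 1,3-bis(benzyloxy)-5-(2-methoxyethenyl)benzene (E/Z mixture)
Conditions: Ph3P(CH2OMe)Cl (1.3 equiv), KOtBu (1.3 equiv), THF, 0 °C to rt
Reagents that add atoms: (methoxymethyl)triphenylphosphonium chloride, COC[P+](c1ccccc1)(c1ccccc1)c1ccccc1.[Cl-]
Why: Wittig olefination of a non-enolisable aromatic aldehyde with the methoxymethylene ylide is a standard one-carbon homologation, the benzyl ethers are inert to the base, and the E/Z ratio is irrelevant because both isomers hydrolyse to the same aldehyde.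

Step 2
Reactants: 2 1,3-bis(benzyloxy)-5-(2-methoxyethenyl)benzene
Product: 3 2-[3,5-bis(benzyloxy)phenyl]acetaldehyde
Conditions: 2 M aq. HCl, THF, 40 °C, short contact time; crude aldehyde used without storage
Reagents that add atoms: water, O
Why: Acid-catalysed enol ether hydrolysis (C-protonation, hydration of the oxocarbenium ion, loss of methanol) should unmask the arylacetaldehyde under conditions that leave aryl benzyl ethers untouched.

Step 3
Reactants: 4 1-bromoundecane
Product: 5 undecylzinc bromide (solution in DMA, titrated with iodine)
Conditions: Zn dust (1.5 equiv), I2 (5 mol %), DMA, 80 °C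
Reagents that add atoms: zinc, [Zn]
Why: Direct oxidative insertion of iodine-activated zinc into a primary alkyl bromide in a polar aprotic solvent should give the alkylzinc halide cleanly, with nothing formed beside it.

Step 4
Reactants: 3 2-[3,5-bis(benzyloxy)phenyl]acetaldehyde
Product: 6 (±)-2-[3,5-bis(benzyloxy)phenyl]-1-bromoethyl acetate (crude, used at once)
Conditions: AcBr (1.05 equiv), CH2Cl2, −20 to 0 °C, no Lewis acid; volatiles removed in vacuo
Reagents that add atoms: acetyl bromide, CC(=O)Br
Why: Uncatalysed addition of an acyl bromide across an aliphatic aldehyde C=O (O-acylation, then bromide capture of the acyloxycarbenium ion) should give the 1-bromoalkyl ester as a racemate, which is all the next step needs, while low temperature and the absence of a Lewis acid spare the benzyl ethers and the electron-rich ring.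

Step 5
Reactants: 6 (±)-2-[3,5-bis(benzyloxy)phenyl]-1-bromoethyl acetate; 5 undecylzinc bromide (1.3 equiv)
Product: 7 (R)-1-[3,5-bis(benzyloxy)phenyl]tridecan-2-yl acetate
Conditions: NiBr2·glyme (10 mol %), chiral bis(oxazoline) ligand (12 mol %), THF/DMA, −10 to 0 °C
Reagents that add atoms: none
Why: A low-valent nickel species should abstract bromine from either enantiomer of 6 to give the same planar α-acetoxyalkyl radical at C2, so the configuration of the racemic electrophile is erased. The radical should be captured by the ligand-bound undecylnickel(II) complex formed by transmetallation from 5, and C(sp3)–C(sp3) reductive elimination from nickel(III) then forms the C2–C3 bond. The closest known reaction type is the nickel-catalysed enantioconvergent Negishi alkyl–alkyl coupling of racemic 1-bromoalkyl esters with alkylzinc halides. No ring is closed; the new stereocentre at C2 is under catalyst control, the chiral ligand together with nickel-binding of the acetate carbonyl oxygen telling apart the two otherwise similar CH2 substituents (benzylic C1 and undecyl). The step needs face selectivity at the radical and substitution faster than loss of HBr towards the conjugated enol acetate. The geminal acetoxy group, which stabilises and anchors the radical, the weakly basic organozinc partner and the low temperature should secure both.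

Step 6
Reactants: 7 (R)-1-[3,5-bis(benzyloxy)phenyl]tridecan-2-yl acetate
Product: 8 (R)-1-(3,5-dihydroxyphenyl)tridecan-2-yl acetate
Conditions: H2 (1 atm), 10 % Pd/C, EtOAc, rt
Reagents that add atoms: none
Why: Hydrogenolysis of aryl benzyl ethers over Pd/C in a neutral, non-nucleophilic solvent should free both phenols, while the secondary acetate (homobenzylic, not benzylic) and the C2 stereocentre are untouched.

**Compound list**
1 | 3,5-bis(benzyloxy)benzaldehyde | O=Cc1cc(OCc2ccccc2)cc(OCc2ccccc2)c1 | starting material
2 | 1,3-bis(benzyloxy)-5-(2-methoxyethenyl)benzene (E/Z mixture) | COC=Cc1cc(OCc2ccccc2)cc(OCc2ccccc2)c1 | intermediate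
3 | 2-[3,5-bis(benzyloxy)phenyl]acetaldehyde | O=CCc1cc(OCc2ccccc2)cc(OCc2ccccc2)c1 | intermediate
4 | 1-bromoundecane | CCCCCCCCCCCBr | starting material
5 | undecylzinc bromide | CCCCCCCCCCC[Zn]Br | intermediate
6 | (±)-2-[3,5-bis(benzyloxy)phenyl]-1-bromoethyl acetate (racemic) | CC(=O)OC(Br)Cc1cc(OCc2ccccc2)cc(OCc2ccccc2)c1 | intermediate
7 | (R)-1-[3,5-bis(benzyloxy)phenyl]tridecan-2-yl acetate | CCCCCCCCCCC[C@H](Cc1cc(OCc2ccccc2)cc(OCc2ccccc2)c1)OC(C)=O | intermediate
8 | (R)-1-(3,5-dihydroxyphenyl)tridecan-2-yl acetate | CCCCCCCCCCC[C@H](Cc1cc(O)cc(O)c1)OC(C)=O | target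

**Step count**
Total: 6 steps. Longest linear sequence: 5 steps (steps 1, 2, 4, 5, 6 from compound 1); step 3 is a one-step side branch.

**Steps most likely to fail, with fallbacks**

1. Step 5. The small acetyl group may give insufficient facial discrimination of the α-acetoxyalkyl radical, and loss of HBr from the electrophile towards the styrenyl enol acetate may outrun the coupling.
Fallback, setting out from 3 (with 4 as the source of the undecyl group) and returning at 7: the same bond is made by a polar, catalyst-controlled carbonyl addition. Compound 4 would be converted with Mg in THF into undecylmagnesium bromide F1. Transmetallation with ZnCl2 (0.5 equiv), with the magnesium salts precipitated by 1,4-dioxane and filtered off, would give diundecylzinc F2. F2 would be added to aldehyde 3 in toluene at −20 °C with Ti(OiPr)4 and a catalytic amount of trans-cyclohexane-1,2-bis(trifluoromethanesulfonamide). The ligand antipode that gives the R carbinol is used; by analogy with simple aldehydes this is expected to be (1S,2S), to be confirmed. The product would be (R)-1-[3,5-bis(benzyloxy)phenyl]tridecan-2-ol F3. Acetylation (Ac2O, pyridine, DMAP, CH2Cl2) would then give 7.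

2. Step 4. The bromo ester may lose HBr to the enol acetate, and acetyl bromide may cleave a benzyl ether or acylate the electron-rich ring.
Fallback, setting out from 3 and returning at 8: the bromo ester is bypassed, and the C2–C3 bond and the stereocentre are made by reagent-controlled allylboration. Aldehyde 3 would be treated in Et2O at −78 °C with the antipode of B-allyldiisopinocampheylborane that gives the R carbinol (expected to be the reagent derived from (−)-α-pinene), followed by NaOH/H2O2 work-up, to give (R)-1-[3,5-bis(benzyloxy)phenyl]pent-4-en-2-ol F4. Acetylation (Ac2O, pyridine, DMAP) would give (R)-1-[3,5-bis(benzyloxy)phenyl]pent-4-en-2-yl acetate F5. Cross-metathesis with 1-decene (second-generation Grubbs catalyst, CH2Cl2, 40 °C) would give (R)-1-[3,5-bis(benzyloxy)phenyl]tridec-4-en-2-yl acetate F6 as an E/Z mixture. Hydrogenation under the conditions of step 6 would saturate the alkene and remove both benzyl groups in one operation, giving 8.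

3. Step 2. The electron-rich arylacetaldehyde may enolise and self-condense under the acidic unmasking conditions.
Fallback, setting out from 1 and returning at 3: the aldehyde is reached by a final oxidation under buffered, non-acidic conditions. Wittig methylenation of 1 (Ph3PCH3Br, KOtBu, THF) would give 1,3-bis(benzyloxy)-5-ethenylbenzene F7. Anti-Markovnikov hydroboration–oxidation (9-BBN, THF; then NaOH/H2O2) would give 2-[3,5-bis(benzyloxy)phenyl]ethanol F8. Dess–Martin oxidation (NaHCO3-buffered CH2Cl2, 0 °C) would give 3, which is taken directly into step 4.

**Further compounds**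
F1 | step 5 | undecylmagnesium bromide | CCCCCCCCCCC[Mg]Br
F2 | step 5 | diundecylzinc | CCCCCCCCCCC[Zn]CCCCCCCCCCC
F3 | step 5 | (R)-1-[3,5-bis(benzyloxy)phenyl]tridecan-2-ol | CCCCCCCCCCC[C@H](Cc1cc(OCc2ccccc2)cc(OCc2ccccc2)c1)O
F4 | step 4 | (R)-1-[3,5-bis(benzyloxy)phenyl]pent-4-en-2-ol | C=CC[C@H](Cc1cc(OCc2ccccc2)cc(OCc2ccccc2)c1)O
F5 | step 4 | (R)-1-[3,5-bis(benzyloxy)phenyl]pent-4-en-2-yl acetate | C=CC[C@H](Cc1cc(OCc2ccccc2)cc(OCc2ccccc2)c1)OC(C)=O
F6 | step 4 | (R)-1-[3,5-bis(benzyloxy)phenyl]tridec-4-en-2-yl acetate (E/Z mixture) | CCCCCCCCC=CC[C@H](Cc1cc(OCc2ccccc2)cc(OCc2ccccc2)c1)OC(C)=O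
F7 | step 2 | 1,3-bis(benzyloxy)-5-ethenylbenzene | C=Cc1cc(OCc2ccccc2)cc(OCc2ccccc2)c1
F8 | step 2 | 2-[3,5-bis(benzyloxy)phenyl]ethanol | OCCc1cc(OCc2ccccc2)cc(OCc2ccccc2)c1
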